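The cyclohexene is cut at C5–C6 and C1–C2. Ring A (the coumarin on C6) and the alkenyl carbon on quaternary C1 are cis, just as C4, C3 and C2 of a coumarin lactone are. A Diels–Alder addition of a silyl diene across the 3,4-bond of a coumarin-3-carboxylate therefore closes the carbocycle, sets C6 in absolute terms and puts the future alkenyl carbon on C1. The allylsilane left behind later moves the alkene to C4=C5. The precursors are ethyl 5,7-dimethoxycoumarin-3-carboxylate, a dienophile that can hold a chiral Lewis acid through two carbonyl groups, and (E)-1-trimethylsilyl-2-methylbutadiene.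

Key step: step 4

Remarks on the chemistry:
- Locants: cyclohexene C1 = quaternary carbon, C4(Me)=C5, C6 = aryl methine; tricyclic intermediates carry benzo[c]chromene locants (C6a = future C1, C10a = future C6).
- Assumption: which antipode of the bis(oxazoline) shields which face of the chelated coumarin cannot be predicted with certainty; the (S,S)-ligand is written, and the (R,R)-ligand is to be taken if the first run gives the mirror-image adduct.
- Assumption: 8 is drawn as the ester-endo epimer at C10; that centre is erased in step 5, so either epimer serves.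
- The ester-derived stereocentre at C6a is erased in step 6, and the quaternary centre is rebuilt in step 8 on the ring-opened ester, where the neighbouring arene directs the methyl group.

Step 1
Reactants: 1 2-hydroxy-4,6-dimethoxybenzaldehyde; 2 diethyl malonate
Product: 4 ethyl 5,7-dimethoxy-2-oxo-2H-chromene-3-carboxylate, via Knoevenagel adduct 3 (not isolated)
Conditions: piperidine (cat.), AcOH (cat.), EtOH, reflux
Reagents that add atoms: none
Why: Knoevenagel condensation of the aldehyde with the malonate is followed by lactonisation of the ortho-phenol onto the cis ester with loss of ethanol, a standard entry to coumarin-3-carboxylates that creates no stereocentre.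

Step 2
Reactants: 5 3-methyl-3-sulfolene
Product: 6 3-methyl-2-(trimethylsilyl)-2,5-dihydrothiophene 1,1-dioxide (racemic)
Conditions: Me3SiCl, then LiN(SiMe3)2 added slowly, THF, −78 °C
Reagents that add atoms: chlorotrimethylsilane, C[Si](C)(C)Cl
Why: Silylation of the alpha-sulfonyl carbanion under in-situ quench traps the anion before it can ring-open, and deprotonation should occur at C2 because the resulting allyl anion then carries the methyl group on its central carbon; the new stereocentre is racemic and disappears in step 3.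

Step 3
Reactants: 6 3-methyl-2-(trimethylsilyl)-2,5-dihydrothiophene 1,1-dioxide
Product: 7 (E)-trimethyl(2-methylbuta-1,3-dien-1-yl)silane
Conditions: NaHCO3, neat, 140 °C, diene distilled off as formed
Reagents that add atoms: none
Why: Cheletropic extrusion of SO2 opens the ring in a disrotatory sense that turns the 2-silyl group outward, so the 1-silyl diene should form as the E isomer.

Step 4
Reactants: 4 ethyl 5,7-dimethoxy-2-oxo-2H-chromene-3-carboxylate; 7 (E)-trimethyl(2-methylbuta-1,3-dien-1-yl)silane
Product: 8 ethyl (6aS,10R,10aS)-1,3-dimethoxy-9-methyl-6-oxo-10-(trimethylsilyl)-6a,7,10,10a-tetrahydro-6H-benzo[c]chromene-6a-carboxylate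
Conditions: Cu(OTf)2 (10 mol %), 2,2'-isopropylidenebis[(4S)-4-tert-butyl-2-oxazoline] (11 mol %), 4 Å MS, CH2Cl2, −20 °C → rt
Reagents that add atoms: none
Why: Proposed new method: the divalent copper–bis(oxazoline) cation should bind the lactone and ester carbonyls of 4 as a six-membered chelate, lowering the LUMO of the C3=C4 bond enough to offset the 5- and 7-methoxy donors, and the diene then adds in a polar, asynchronous [4+2] cycloaddition in which its silyl-bearing terminus bonds first to coumarin C4 (the allyl cation so formed is tertiary and beta to silicon) before C3 closes onto the CH2 terminus. The closest known reactions are the thermal, high-pressure and achiral Lewis-acid Diels–Alder additions of 3-alkoxycarbonylcoumarins to 1,3-dienes and the Cu(OTf)2–bis(oxazoline) catalysis of two-point-binding alkylidene malonates. The carbocycle is closed by the intermolecular cycloaddition itself, suprafacially on both partners, the C6a–C7 bond completing a six-membered ring fused to the lactone. C6a and C10a come out cis because the dienophile double bond is locked cis inside the coumarin ring, their absolute configuration is set by the ligand shielding one face of the planar chelate, and C10 follows from an ester-endo approach of the E-diene. The step needs regioselectivity, which the 2-methyl group and the beta-silicon effect secure by acting in the same sense, and facial selectivity, which the rigid two-point binding of the 2-oxo/3-ester pair secures.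

Step 5
Reactants: 8 ethyl (6aS,10R,10aS)-1,3-dimethoxy-9-methyl-6-oxo-10-(trimethylsilyl)-6a,7,10,10a-tetrahydro-6H-benzo[c]chromene-6a-carboxylate
Product: 9 ethyl (6aS,10aS)-1,3-dimethoxy-9-methyl-6-oxo-6a,7,8,10a-tetrahydro-6H-benzo[c]chromene-6a-carboxylate
Conditions: CF3CO2H (3 equiv), CH2Cl2, 0 °C, short contact; NaHCO3 quench
Reagents that add atoms: none
Why: Protodesilylation of the allylsilane (SE2') puts the proton on C8 and, through the beta-silyl tertiary cation at C9, moves the alkene to C9=C10 (future C4=C5) with loss of the C10 stereocentre, the allylsilane being far more nucleophilic than the alkene it leaves behind.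

Step 6
Reactants: 9 ethyl (6aS,10aS)-1,3-dimethoxy-9-methyl-6-oxo-6a,7,8,10a-tetrahydro-6H-benzo[c]chromene-6a-carboxylate
Product: 10 (6aS,10aR)-1,3-dimethoxy-9-methyl-6a,7,8,10a-tetrahydro-6H-benzo[c]chromen-6-one (cis-fused)
Conditions: LiCl, H2O, DMSO, 150 °C
Reagents that add atoms: none
Why: Krapcho dealkoxycarbonylation (chloride dealkylates the ethyl ester, the carboxylate loses CO2 and the lactone enolate is protonated) removes the activating group; the C6a configuration is of no consequence because step 8 passes through an enolate again, while C10a is not acidic and is retained.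

Step 7
Reactants: 10 (6aS,10aR)-1,3-dimethoxy-9-methyl-6a,7,8,10a-tetrahydro-6H-benzo[c]chromen-6-one
Product: 12 methyl (1S,2R)-2-[2-(tert-butyldimethylsilyloxy)-4,6-dimethoxyphenyl]-4-methylcyclohex-3-ene-1-carboxylate, via sodium phenolate ester 11 (not isolated)
Conditions: NaOMe, MeOH, 0 °C → rt; evaporate; t-BuMe2SiCl, imidazole, DMF, rt
Reagents that add atoms: sodium methoxide, [Na+].[O-]C; tert-butyldimethylsilyl chloride, CC(C)(C)[Si](C)(C)Cl
Why: Transesterifying ring-opening of the aryl lactone (methoxide adds, the less basic phenoxide leaves and stays open) is followed by O-silylation of that phenoxide, which frees the arene from the ring so that it can direct step 8; no stereocentre is formed and any epimerisation next to the ester is harmless.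

Step 8
Reactants: 12 methyl (1S,2R)-2-[2-(tert-butyldimethylsilyloxy)-4,6-dimethoxyphenyl]-4-methylcyclohex-3-ene-1-carboxylate
Product: 14 methyl (1S,2S)-2-[2-(tert-butyldimethylsilyloxy)-4,6-dimethoxyphenyl]-1,4-dimethylcyclohex-3-ene-1-carboxylate, via lithium ester enolate 13 (not isolated)
Conditions: LiN(i-Pr)2, THF, −78 °C; MeI, DMPU, −78 → −20 °C
Reagents that add atoms: iodomethane, CI
Why: In this ester-enolate alkylation, allylic 1,3-strain between the enolate oxygens and the neighbouring ring carbon forces the bulky aryl group pseudo-axial, so iodomethane should enter the opposite face and the new quaternary centre (future C1) should carry the methyl group trans and the ester carbon cis to the arene.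

Step 9
Reactants: 14 methyl (1S,2S)-2-[2-(tert-butyldimethylsilyloxy)-4,6-dimethoxyphenyl]-1,4-dimethylcyclohex-3-ene-1-carboxylate
Product: 16 2-[(1R,6S)-6-ethynyl-3,6-dimethylcyclohex-2-en-1-yl]-3,5-dimethoxyphenol, via silyl-protected aldehyde 15 (not isolated)
Conditions: i-Bu2AlH, CH2Cl2, −78 °C; MeOH; then K2CO3, dimethyl (1-diazo-2-oxopropyl)phosphonate, MeOH, 0 °C → rt
Reagents that add atoms: dimethyl (1-diazo-2-oxopropyl)phosphonate, CC(=O)C(=[N+]=[N-])P(=O)(OC)OC
Why: Partial reduction of the hindered ester, whose tetrahedral aluminate is stable at −78 °C, releases the non-enolisable aldehyde on methanol quench, and Seyferth–Gilbert homologation with the Ohira–Bestmann reagent (1,2-hydrogen shift of the alkylidene carbene) should give the terminal alkyne while K2CO3/MeOH methanolyses the aryl silyl ether; both stereocentres are untouched.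

Step 10
Reactants: 16 2-[(1R,6S)-6-ethynyl-3,6-dimethylcyclohex-2-en-1-yl]-3,5-dimethoxyphenol
Product: 17 3-[(1R,6S)-6-ethynyl-3,6-dimethylcyclohex-2-en-1-yl]-2-hydroxy-4,6-dimethoxybenzaldehyde
Conditions: MgCl2, Et3N, (CH2O)n, MeCN, reflux
Reagents that add atoms: paraformaldehyde (as formaldehyde), C=O
Why: In the magnesium-phenoxide-directed ortho-formylation (Casnati–Skattebøl reaction), formaldehyde is delivered inside the magnesium chelate to the only free ortho position and a second formaldehyde oxidises the benzylic alkoxide to the aldehyde, so the position para to the hydroxyl is left alone.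

Step 11
Reactants: 17 3-[(1R,6S)-6-ethynyl-3,6-dimethylcyclohex-2-en-1-yl]-2-hydroxy-4,6-dimethoxybenzaldehyde
Product: 19 8-[(1R,6S)-6-ethynyl-3,6-dimethylcyclohex-2-en-1-yl]-5,7-dimethoxy-2H-chromen-2-one, via ester ylide 18 (not isolated)
Conditions: Ph3P=C=C=O, toluene, 110 °C
Reagents that add atoms: (triphenylphosphoranylidene)ketene, O=C=C=P(c1ccccc1)(c1ccccc1)c1ccccc1
Why: In the Bestmann coumarin annulation the phenol O–H adds across the C=C bond of the ketenylidene ylide and the resulting ester ylide closes by intramolecular Wittig reaction onto the ortho-aldehyde, building the pyranone of ring A under neutral conditions.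

Step 12
Reactants: 20 5,7-dimethoxycoumarin
Product: 21 8-iodo-5,7-dimethoxy-2H-chromen-2-one
Conditions: N-iodosuccinimide, CF3CO2H (cat.), MeCN, rt
Reagents that add atoms: N-iodosuccinimide, O=C1CCC(=O)N1I
Why: Electrophilic aromatic iodination is expected at C8, which is ortho to the 7-methoxy group and O1 and para to the 5-methoxy group, whereas C6 is flanked by two methoxy groups and C3 lies in the electron-poor pyranone ring.

Step 13
Reactants: 19 8-[(1R,6S)-6-ethynyl-3,6-dimethylcyclohex-2-en-1-yl]-5,7-dimethoxy-2H-chromen-2-one; 21 8-iodo-5,7-dimethoxy-2H-chromen-2-one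
Product: 22 8-{[(1S,2R)-2-(5,7-dimethoxy-2-oxo-2H-chromen-8-yl)-1,4-dimethylcyclohex-3-en-1-yl]ethynyl}-5,7-dimethoxy-2H-chromen-2-one
Conditions: Pd(PPh3)2Cl2 (5 mol %), CuI (10 mol %), Et3N, DMF, 60 °C
Reagents that add atoms: none
Why: Sonogashira coupling (oxidative addition of zerovalent palladium into the aryl iodide, transmetalation from the copper acetylide, reductive elimination) joins the two halves without touching either stereocentre or the lactones.

Step 14
Reactants: 22 8-{[(1S,2R)-2-(5,7-dimethoxy-2-oxo-2H-chromen-8-yl)-1,4-dimethylcyclohex-3-en-1-yl]ethynyl}-5,7-dimethoxy-2H-chromen-2-one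
Product: 23 8-{(Z)-2-[(1R,2R)-2-(5,7-dimethoxy-2-oxo-2H-chromen-8-yl)-1,4-dimethylcyclohex-3-en-1-yl]ethenyl}-5,7-dimethoxy-2H-chromen-2-one (CNP0164660.3)
Conditions: H2 (1 atm), Pd/CaCO3 poisoned with Pb(OAc)2, quinoline, EtOAc, rt
Reagents that add atoms: none
Why: In the Lindlar semi-hydrogenation both hydrogen atoms are delivered from the poisoned palladium surface to the same face of the alkyne, which should give the Z-alkene while the trisubstituted ring alkene and the two coumarin C3=C4 bonds are left alone.

Compound list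
1 | 2-hydroxy-4,6-dimethoxybenzaldehyde | COc1cc(O)c(C=O)c(OC)c1 | starting material
2 | diethyl malonate | CCOC(=O)CC(=O)OCC | starting material
3 | diethyl 2-[(2-hydroxy-4,6-dimethoxyphenyl)methylidene]propanedioate | CCOC(=O)C(=Cc1c(O)cc(OC)cc1OC)C(=O)OCC | intermediate
4 | ethyl 5,7-dimethoxy-2-oxo-2H-chromene-3-carboxylate | CCOC(=O)c1cc2c(OC)cc(OC)cc2oc1=O | intermediate
5 | 3-methyl-3-sulfolene (3-methyl-2,5-dihydrothiophene 1,1-dioxide) | CC1=CCS(=O)(=O)C1 | starting material
6 | 3-methyl-2-(trimethylsilyl)-2,5-dihydrothiophene 1,1-dioxide (racemic) | CC1=CCS(=O)(=O)C1[Si](C)(C)C | intermediate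
7 | (E)-trimethyl(2-methylbuta-1,3-dien-1-yl)silane | C[Si](C)(C)/C=C(\C)C=C | intermediate
8 | ethyl (6aS,10R,10aS)-1,3-dimethoxy-9-methyl-6-oxo-10-(trimethylsilyl)-6a,7,10,10a-tetrahydro-6H-benzo[c]chromene-6a-carboxylate (cis-fused; silyl group cis to the ester) | O=C1Oc2cc(OC)cc(OC)c2[C@@H]2[C@@H]([Si](C)(C)C)C(C)=CC[C@]12C(=O)OCC | intermediate
9 | ethyl (6aS,10aS)-1,3-dimethoxy-9-methyl-6-oxo-6a,7,8,10a-tetrahydro-6H-benzo[c]chromene-6a-carboxylate (cis-fused) | O=C1Oc2cc(OC)cc(OC)c2[C@@H]2C=C(C)CC[C@]12C(=O)OCC | intermediate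
10 | (6aS,10aR)-1,3-dimethoxy-9-methyl-6a,7,8,10a-tetrahydro-6H-benzo[c]chromen-6-one (cis-fused) | O=C1Oc2cc(OC)cc(OC)c2[C@@H]2C=C(C)CC[C@H]12 | intermediate
11 | sodium 2-[(1R,6S)-6-(methoxycarbonyl)-3-methylcyclohex-2-en-1-yl]-3,5-dimethoxyphenolate | [Na+].COC(=O)[C@H]1CCC(C)=C[C@H]1c1c(OC)cc(OC)cc1[O-] | intermediate
12 | methyl (1S,2R)-2-[2-(tert-butyldimethylsilyloxy)-4,6-dimethoxyphenyl]-4-methylcyclohex-3-ene-1-carboxylate (cis) | COC(=O)[C@H]1CCC(C)=C[C@H]1c1c(OC)cc(OC)cc1O[Si](C)(C)C(C)(C)C | intermediate
13 | lithium enolate of 12: lithium methoxy{(2S)-2-[2-(tert-butyldimethylsilyloxy)-4,6-dimethoxyphenyl]-4-methylcyclohex-3-en-1-ylidene}methanolate | [Li+].COC([O-])=C1CCC(C)=C[C@H]1c1c(OC)cc(OC)cc1O[Si](C)(C)C(C)(C)C | intermediate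
14 | methyl (1S,2S)-2-[2-(tert-butyldimethylsilyloxy)-4,6-dimethoxyphenyl]-1,4-dimethylcyclohex-3-ene-1-carboxylate (methyl trans, ester cis to the arene) | COC(=O)[C@@]1(C)CCC(C)=C[C@H]1c1c(OC)cc(OC)cc1O[Si](C)(C)C(C)(C)C | intermediate
15 | (1S,2S)-2-[2-(tert-butyldimethylsilyloxy)-4,6-dimethoxyphenyl]-1,4-dimethylcyclohex-3-ene-1-carbaldehyde | O=C[C@@]1(C)CCC(C)=C[C@H]1c1c(OC)cc(OC)cc1O[Si](C)(C)C(C)(C)C | intermediate
16 | 2-[(1R,6S)-6-ethynyl-3,6-dimethylcyclohex-2-en-1-yl]-3,5-dimethoxyphenol | C#C[C@@]1(C)CCC(C)=C[C@H]1c1c(OC)cc(OC)cc1O | intermediate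
17 | 3-[(1R,6S)-6-ethynyl-3,6-dimethylcyclohex-2-en-1-yl]-2-hydroxy-4,6-dimethoxybenzaldehyde | C#C[C@@]1(C)CCC(C)=C[C@H]1c1c(OC)cc(OC)c(C=O)c1O | intermediate
18 | 2-[(1R,6S)-6-ethynyl-3,6-dimethylcyclohex-2-en-1-yl]-6-formyl-3,5-dimethoxyphenyl (triphenyl-λ5-phosphanylidene)acetate | C#C[C@@]1(C)CCC(C)=C[C@H]1c1c(OC)cc(OC)c(C=O)c1OC(=O)C=P(c1ccccc1)(c1ccccc1)c1ccccc1 | intermediate
19 | 8-[(1R,6S)-6-ethynyl-3,6-dimethylcyclohex-2-en-1-yl]-5,7-dimethoxy-2H-chromen-2-one | C#C[C@@]1(C)CCC(C)=C[C@H]1c1c(OC)cc(OC)c2ccc(=O)oc12 | intermediate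
20 | 5,7-dimethoxycoumarin | COc1cc(OC)c2ccc(=O)oc2c1 | starting material
21 | 8-iodo-5,7-dimethoxy-2H-chromen-2-one | COc1cc(OC)c2ccc(=O)oc2c1I | intermediate
22 | 8-{[(1S,2R)-2-(5,7-dimethoxy-2-oxo-2H-chromen-8-yl)-1,4-dimethylcyclohex-3-en-1-yl]ethynyl}-5,7-dimethoxy-2H-chromen-2-one | COc1cc(OC)c2ccc(=O)oc2c1C#C[C@@]1(C)CCC(C)=C[C@H]1c1c(OC)cc(OC)c2ccc(=O)oc12 | intermediate
23 | 8-{(Z)-2-[(1R,2R)-2-(5,7-dimethoxy-2-oxo-2H-chromen-8-yl)-1,4-dimethylcyclohex-3-en-1-yl]ethenyl}-5,7-dimethoxy-2H-chromen-2-one | COc1cc(OC)c2ccc(=O)oc2c1/C=C\[C@@]1(C)CCC(C)=C[C@H]1c1c(OC)cc(OC)c2ccc(=O)oc12 | target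

Total step count: 14.
Longest linear sequence: 12 steps (5 → 6 → 7 → 8 → 9 → 10 → 12 → 14 → 16 → 17 → 19 → 22 → 23; steps 2–11, 13 and 14).

Steps most likely to fail

1. Step 4 (the one step proposed as a new method). The copper chelate may activate the donor-substituted coumarin too weakly, or the ligand may discriminate the two faces of the chelate poorly. The fallback uses known chemistry and sets out from 4 and 7. They are combined without a chiral catalyst, in a sealed tube (toluene, 170 °C, trace of BHT) or at about 10 kbar in CH2Cl2, the established modes for 3-alkoxycarbonylcoumarins and 1,3-dienes. This should give 8 as a racemate, that is, together with its mirror image ethyl (6aR,10S,10aR)-1,3-dimethoxy-9-methyl-6-oxo-10-(trimethylsilyl)-6a,7,10,10a-tetrahydro-6H-benzo[c]chromene-6a-carboxylate F1. Preparative chromatography on a chiral stationary phase (amylose tris(3,5-dimethylphenylcarbamate)) separates the two, and the route is rejoined at 8.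

2. Step 9. Reduction of the hindered ester may run past the aldehyde level, or the homologation may stall beside the quaternary centre. The fallback sets out from 14 and uses the lactone to hold the aldehyde oxidation level. Bu4NF in THF frees the phenoxide, which should close onto the cis ester to give the lactone (6aS,10aS)-1,3-dimethoxy-6a,9-dimethyl-6a,7,8,10a-tetrahydro-6H-benzo[c]chromen-6-one F2. Reduction with i-Bu2AlH at −78 °C should then stop at the lactol (6aS,10aS)-1,3-dimethoxy-6a,9-dimethyl-6a,7,8,10a-tetrahydro-6H-benzo[c]chromen-6-ol F3, because the cyclic hemiacetal aluminate does not collapse. The Ohira–Bestmann reagent with K2CO3 in MeOH converts the lactol, through its open hydroxy-aldehyde form, into 16, where the route is rejoined.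

3. Step 14. The semi-hydrogenation may stall on the doubly hindered alkyne, run on to the alkane, or isomerise the Z-alkene. The fallback sets the geometry before the carbon–carbon bond is made and sets out from 19 and 21, bypassing steps 13 and 14. Rhodium-catalysed trans-hydroboration of 19 with pinacolborane ([Rh(cod)Cl]2, P(i-Pr)3, Et3N, cyclohexane, rt) should give the (Z)-alkenylboronate 8-[(1R,6R)-3,6-dimethyl-6-[(Z)-2-(4,4,5,5-tetramethyl-1,3,2-dioxaborolan-2-yl)ethenyl]cyclohex-2-en-1-yl]-5,7-dimethoxy-2H-chromen-2-one F4. Stereoretentive Suzuki–Miyaura coupling of this boronate with 21 (Pd(dppf)Cl2, K3PO4, dioxane/H2O, 60 °C) arrives at 23.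

Further compounds
F1 | step 4 | ethyl (6aR,10S,10aR)-1,3-dimethoxy-9-methyl-6-oxo-10-(trimethylsilyl)-6a,7,10,10a-tetrahydro-6H-benzo[c]chromene-6a-carboxylate | O=C1Oc2cc(OC)cc(OC)c2[C@H]2[C@H]([Si](C)(C)C)C(C)=CC[C@@]12C(=O)OCC
F2 | step 9 | (6aS,10aS)-1,3-dimethoxy-6a,9-dimethyl-6a,7,8,10a-tetrahydro-6H-benzo[c]chromen-6-one | O=C1Oc2cc(OC)cc(OC)c2[C@@H]2C=C(C)CC[C@]12C
F3 | step 9 | (6aS,10aS)-1,3-dimethoxy-6a,9-dimethyl-6a,7,8,10a-tetrahydro-6H-benzo[c]chromen-6-ol (anomeric mixture) | OC1Oc2cc(OC)cc(OC)c2[C@@H]2C=C(C)CC[C@]12C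
F4 | step 14 | 8-[(1R,6R)-3,6-dimethyl-6-[(Z)-2-(4,4,5,5-tetramethyl-1,3,2-dioxaborolan-2-yl)ethenyl]cyclohex-2-en-1-yl]-5,7-dimethoxy-2H-chromen-2-one | CC1(C)OB(/C=C\[C@@]2(C)CCC(C)=C[C@H]2c2c(OC)cc(OC)c3ccc(=O)oc23)OC1(C)C
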